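**Plan**

Numbering (abietane): ring B = C5–C10; ring C = C8, C9, C11–C14; acid chain C1–C3; isopropenyl C4/C18/C19; C20 = methyl on C10; C21 = a temporary carboxyl carbon on C6.
Enabling feature: ring C is a 1,4-hydroquinone (oxygen on C11 and C14) with the C7 ketone on C8. One oxidation level higher, C8=C9 is a localised quinone alkene, and with the enol C6=C7 of that ketone it forms a 1-hydroxy diene (a vinyl quinone). This diene falls back to the aromatic acyl hydroquinone after a [4+2] addition.
Cuts: C4=C18 (methylenation); C6–C21 with C21–O–C4 (a γ-lactone absent from the target, lost as CO2); then C5–C6 and C9–C10 together (intramolecular Diels–Alder); then the ester bond C21–O, the acyl bonds C6–C21 and C7–C8, and C1–C2 (Johnson–Claisen).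
Forward: the C1–C5/C10 chain is built from (R)-lactate and joined, as the ester of its C4 carbinol, to an aroylacetate made from 1,2,4-trimethoxybenzene (ring C). After oxidation to the quinone, ring B and the temporary lactone arise in one step. The lactone is then cleaved and C4 goes from carbinol to ketone to methylene.
Stereochemistry: C4 (R) comes from lactate, and the chair Claisen sets the E alkene (C4 cis to C20). Suprafacial addition turns E into the 5α-H/10β-CH3 relation, and A(1,3) strain at C4 picks the alkene face and hence the absolute configuration. C4 and C6 are erased afterwards.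

Key step: step 12

Remark on the chemistry: C6 in 17–20 is drawn for the cis-fused lactone. As the α-carbon of a β-dicarbonyl unit it is configurationally labile, and it becomes CH2 in step 13, so it has no bearing on the target.

**Route**

Step 1
Reactants: 1 methyl (R)-lactate
Product: 2 methyl (2R)-2-[(tert-butyldimethylsilyl)oxy]propanoate
Conditions: TBSCl, imidazole, DMF, 0 °C to rt
Reagents that add atoms: tert-butyldimethylsilyl chloride CC(C)(C)[Si](C)(C)Cl
Why: Standard silyl ether protection of a secondary alcohol, which does not touch the carbinol stereocentre (the later C4).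

Step 2
Reactants: 2 methyl (2R)-2-[(tert-butyldimethylsilyl)oxy]propanoate
Product: 3 (2R)-2-[(tert-butyldimethylsilyl)oxy]propanal
Conditions: i-Bu2AlH (1.05 equiv), CH2Cl2, −78 °C; aq. potassium sodium tartrate
Reagents that add atoms: none
Why: Partial ester reduction stops at the aldehyde because the tetrahedral aluminium hemiacetal survives at −78 °C, and α-silyloxy aldehydes of this kind should keep their configuration when used directly.

Step 3
Reactants: 3 (2R)-2-[(tert-butyldimethylsilyl)oxy]propanal
Product: 4 (4R)-4-[(tert-butyldimethylsilyl)oxy]-2-methylpent-1-en-3-ol (both C3 epimers)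
Conditions: CH2=C(CH3)MgBr, THF, −78 to 0 °C; H2O
Reagents that add atoms: isopropenylmagnesium bromide C=C(C)[Mg]Br
Why: Grignard 1,2-addition to the aldehyde, in which the new carbinol centre may form as a mixture because it becomes the sp2 carbon C5 in step 4.

Step 4
Reactants: 4 (4R)-4-[(tert-butyldimethylsilyl)oxy]-2-methylpent-1-en-3-ol
Product: 6 ethyl (4E,6R)-6-[(tert-butyldimethylsilyl)oxy]-4-methylhept-4-enoate, via ketene acetal 5 (not isolated)
Conditions: CH3C(OEt)3 (6 equiv), EtCO2H (cat.), 140 °C, EtOH distilled off
Reagents that add atoms: triethyl orthoacetate CCOC(C)(OCC)OCC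
Why: Johnson–Claisen [3,3] rearrangement through a chair with the CH(OTBS)CH3 group equatorial should give the E trisubstituted alkene (C4 cis to the C20 methyl) and forms C1–C2, from either carbinol epimer and without touching C4.

Step 5
Reactants: 6 ethyl (4E,6R)-6-[(tert-butyldimethylsilyl)oxy]-4-methylhept-4-enoate
Product: 7 ethyl (4E,6R)-6-hydroxy-4-methylhept-4-enoate
Conditions: HF·pyridine, THF–pyridine, 0 °C to rt
Reagents that add atoms: none
Why: Buffered fluoride desilylation cleaves only the Si–O bond, so the allylic carbinol is not ionised and both its R configuration and the E alkene are kept.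

Step 6
Reactants: 8 1,2,4-trimethoxybenzene
Product: 10 2-(2,3,6-trimethoxyphenyl)propan-2-ol, via aryllithium 9 (not isolated)
Conditions: n-BuLi, THF, 0 °C to rt; acetone, −78 °C to rt; H2O
Reagents that add atoms: acetone CC(C)=O
Why: Directed ortho-lithiation takes place at C3, the position flanked by two methoxy groups, and carbonyl addition places the three carbons of the later isopropyl group on C13.

Step 7
Reactants: 10 2-(2,3,6-trimethoxyphenyl)propan-2-ol
Product: 11 1,2,4-trimethoxy-3-(propan-2-yl)benzene
Conditions: Et3SiH, CF3CO2H, CH2Cl2, 0 °C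
Reagents that add atoms: none
Why: Ionic hydrogenation works because the tertiary benzylic cation forms readily and is trapped by the silane, and any styrene formed by elimination re-enters through the same cation.

Step 8
Reactants: 11 1,2,4-trimethoxy-3-(propan-2-yl)benzene
Product: 12 1-[2,4,5-trimethoxy-3-(propan-2-yl)phenyl]ethan-1-one
Conditions: Ac2O, Sc(OTf)3 (10 mol %), MeNO2, 50 °C
Reagents that add atoms: acetic anhydride CC(=O)OC(C)=O
Why: Catalytic Friedel–Crafts acylation should go to the one free position that is ortho to one methoxy group and para to another (the later C8), which leaves C9–H, and the mild catalyst avoids demethylation.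

Step 9
Reactants: 12 1-[2,4,5-trimethoxy-3-(propan-2-yl)phenyl]ethan-1-one
Product: 13 methyl 3-oxo-3-[2,4,5-trimethoxy-3-(propan-2-yl)phenyl]propanoate
Conditions: NaH (2.5 equiv), (MeO)2CO, THF, reflux; 1 M HCl
Reagents that add atoms: dimethyl carbonate COC(=O)OC
Why: Crossed Claisen condensation of the methyl ketone enolate with a carbonate is driven by deprotonation of the β-keto ester product and installs C21.

Step 10
Reactants: 13 methyl 3-oxo-3-[2,4,5-trimethoxy-3-(propan-2-yl)phenyl]propanoate; 7 ethyl (4E,6R)-6-hydroxy-4-methylhept-4-enoate
Product: 14 ethyl (4E,6R)-4-methyl-6-({3-oxo-3-[2,4,5-trimethoxy-3-(propan-2-yl)phenyl]propanoyl}oxy)hept-4-enoate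
Conditions: DMAP (30 mol %), toluene, reflux, 4 Å molecular sieves
Reagents that add atoms: none
Why: DMAP-catalysed transesterification is specific for β-keto esters, so the plain ethyl ester stays, it exchanges at the acyl–oxygen bond so C4 keeps its configuration, and it runs well below the temperature of a Carroll rearrangement.

Step 11
Reactants: 14 ethyl (4E,6R)-4-methyl-6-({3-oxo-3-[2,4,5-trimethoxy-3-(propan-2-yl)phenyl]propanoyl}oxy)hept-4-enoate
Product: 15 ethyl (4E,6R)-6-({3-[4-methoxy-3,6-dioxo-5-(propan-2-yl)cyclohexa-1,4-dien-1-yl]-3-oxopropanoyl}oxy)-4-methylhept-4-enoate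
Conditions: (NH4)2Ce(NO3)6 (2.5 equiv), MeCN–H2O 4:1, 0 °C, 15 min; extracted into toluene, used at once
Reagents that add atoms: water O
Why: Oxidative demethylation of a para-dimethoxyarene takes only the para pair O11/O14 to the 1,4-quinone and leaves the C12 methoxy group as a vinylogous ester, and the fast oxidation of the electron-rich arene should outrun oxidation of the β-dicarbonyl unit.

Step 12
Reactants: 15 acyl quinone (toluene solution from step 11)
Product: 19 hydroquinone β-keto-γ-lactone (4R; 5α-H; 6α-H; 10β-CH3), via Z-enol 16 (not isolated), via cycloadduct 17 (not isolated), via quinone lactone 18 (not isolated)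
Conditions: activated MnO2 (5 equiv), PhMe–(CF3)2CHOH 9:1 (2 mM), under argon, dark, 70 °C; filtered; aq. Na2S2O4
Reagents that add atoms: none
Why: Proposed new method: mechanism — 15 enolises to the chelated Z-enol 16, whose C6=C7 bond and the localised quinone bond C8=C9 form an electron-poor 1-hydroxy diene held s-cis by the O7–H···O14 hydrogen bond and carrying C21 on the outer position of C6; this diene adds suprafacially to the tethered C5=C10 alkene (inverse-demand [4+2], C5–C6 bonding ahead of C9–C10) to give 17, which aromatises to 19 by two proton shifts (C9–H to O11, O7–H to O14). The closest known reaction type is the intramolecular vinyl quinone Diels–Alder reaction, in which a three-atom tether on the vinyl terminus likewise delivers an unactivated trisubstituted alkene so that its CH carbon bonds to the vinyl terminus and its fully substituted carbon to the quinone ring carbon; what is new is the use of a β-keto ester enol as the vinyl unit and of an ester as the tether. Ring B closes as the six-membered ring of the cycloaddition and the temporary γ-lactone (C6–C21–O–C4–C5) as the five-membered ring of a type 1 intramolecular closure, 5-exo with respect to the alkene. C5 and C10 are fixed relative to each other by the suprafacial addition to the E alkene (C4 cis to C20 gives 5α-H with 10β-CH3) and in the absolute sense by the 4R carbinol carbon, whose C–H bond must eclipse C5=C10 to escape A(1,3) strain with the C20 methyl group, so that the tether oxygen, and with it the diene, can reach only one alkene face; C6 follows from the fold of the tether but is labile and is erased in step 13, and C9 loses its hydrogen at once. The step needs regioselectivity (C6 to C5 and C9 to C10, not the reverse), chemoselectivity for the carbon diene over the O7=C7–C8=C9 heterodiene and facial selectivity: the short tether allows only the fused mode, this mode also puts the developing positive charge on tertiary C10, and the face is settled by C4. MnO2 returns to the quinone level whatever is reduced by hydrogen exchange between 19 and unreacted 15, so that all material can cyclise, and the dithionite wash then brings 18 back to 19.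

Step 13
Reactants: 19 hydroquinone β-keto-γ-lactone
Product: 21 3-{(1S,2R)-5,8-dihydroxy-2-[(1R)-1-hydroxyethyl]-7-methoxy-1-methyl-4-oxo-6-(propan-2-yl)-1,2,3,4-tetrahydronaphthalen-1-yl}propanoic acid, via β-keto acid 20 (not isolated)
Conditions: 1 M H2SO4, dioxane–H2O 1:1 (degassed), 95 °C
Reagents that add atoms: water O
Why: In this classical acid hydrolysis–decarboxylation of an α-acyl-γ-butyrolactone water opens the lactone at the acyl–oxygen bond, β-keto acid 20 loses CO2 irreversibly to leave C6H2, the ethyl ester is hydrolysed in the same pot, any coumarin-type translactonised isomer of 19 funnels to the same product, and C5 and C10 carry neither an acidic hydrogen nor a leaving group.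

Step 14
Reactants: 21 hydroxy acid
Product: 23 3-[(1S,2R)-2-acetyl-5,8-dihydroxy-7-methoxy-1-methyl-4-oxo-6-(propan-2-yl)-1,2,3,4-tetrahydronaphthalen-1-yl]propanoic acid, via quinone diketone 22 (not isolated)
Conditions: Dess–Martin periodinane (2.5 equiv), CH2Cl2, 0 °C to rt; then aq. Na2S2O4
Reagents that add atoms: none
Why: Dess–Martin oxidation takes the C4 carbinol to the methyl ketone and unavoidably takes ring C to the fully substituted quinone 22, which dithionite returns selectively to the hydroquinone because ketones are inert to it, while the near-neutral medium avoids enolisation at C5 and furan formation from the 1,4-diketone.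

Step 15
Reactants: 23 methyl ketone
Product: 24 3-[(1S,2S)-5,8-dihydroxy-7-methoxy-1-methyl-4-oxo-6-(propan-2-yl)-2-(prop-1-en-2-yl)-1,2,3,4-tetrahydronaphthalen-1-yl]propanoic acid (target)
Conditions: KOt-Bu (3 equiv), THF, 0 °C, under argon; Ph3P=CH2 (3 equiv, from Ph3PCH3Br and KOt-Bu), 0 °C to rt; 1 M HCl (cold, brief)
Reagents that add atoms: methyltriphenylphosphonium bromide C[P+](c1ccccc1)(c1ccccc1)c1ccccc1.[Br-]
Why: In this Wittig methylenation the C14 phenoxide turns the C7 ketone into an unreactive vinylogous carboxylate and the carboxylate is inert, so the ylide should attack only the C4 methyl ketone, and any kinetic enolisation should go to the CH3 side so that C5 is kept.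

**Compound list**

1 | methyl (R)-lactate | C[C@@H](O)C(=O)OC | starting material
2 | methyl (2R)-2-[(tert-butyldimethylsilyl)oxy]propanoate | C[C@@H](O[Si](C)(C)C(C)(C)C)C(=O)OC | intermediate
3 | (2R)-2-[(tert-butyldimethylsilyl)oxy]propanal | C[C@@H](O[Si](C)(C)C(C)(C)C)C=O | intermediate
4 | (4R)-4-[(tert-butyldimethylsilyl)oxy]-2-methylpent-1-en-3-ol, both C3 epimers | C=C(C)C(O)[C@@H](C)O[Si](C)(C)C(C)(C)C | intermediate
5 | 1-ethoxyvinyl ether (mixed ketene acetal) of 4 | C=C(OCC)OC(C(C)=C)[C@@H](C)O[Si](C)(C)C(C)(C)C | intermediate
6 | ethyl (4E,6R)-6-[(tert-butyldimethylsilyl)oxy]-4-methylhept-4-enoate | CCOC(=O)CC/C(C)=C/[C@@H](C)O[Si](C)(C)C(C)(C)C | intermediate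
7 | ethyl (4E,6R)-6-hydroxy-4-methylhept-4-enoate | CCOC(=O)CC/C(C)=C/[C@@H](C)O | intermediate
8 | 1,2,4-trimethoxybenzene | COc1ccc(OC)c(OC)c1 | starting material
9 | 2,3,6-trimethoxyphenyllithium | COc1ccc(OC)c([Li])c1OC | intermediate
10 | 2-(2,3,6-trimethoxyphenyl)propan-2-ol | COc1ccc(OC)c(C(C)(C)O)c1OC | intermediate
11 | 1,2,4-trimethoxy-3-(propan-2-yl)benzene | COc1ccc(OC)c(C(C)C)c1OC | intermediate
12 | 1-[2,4,5-trimethoxy-3-(propan-2-yl)phenyl]ethan-1-one | CC(=O)c1cc(OC)c(OC)c(C(C)C)c1OC | intermediate
13 | methyl 3-oxo-3-[2,4,5-trimethoxy-3-(propan-2-yl)phenyl]propanoate | COC(=O)CC(=O)c1cc(OC)c(OC)c(C(C)C)c1OC | intermediate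
14 | aroylacetate of 7 (trimethoxyarene; 4R; E alkene) | CCOC(=O)CC/C(C)=C/[C@@H](C)OC(=O)CC(=O)c1cc(OC)c(OC)c(C(C)C)c1OC | intermediate
15 | acyl quinone (11,14-quinone of 14; C9–H free) | CCOC(=O)CC/C(C)=C/[C@@H](C)OC(=O)CC(=O)C1=CC(=O)C(OC)=C(C(C)C)C1=O | intermediate
16 | Z-enol of 15 (C6=C7–OH, C21 cis to O7, trans to C8) | CCOC(=O)CC/C(C)=C/[C@@H](C)OC(=O)/C=C(\O)C1=CC(=O)C(OC)=C(C(C)C)C1=O | intermediate
17 | primary [4+2] adduct (7-hydroxy-7(8)-ene-11,14-dione; 9α-H; lactone as in 19) | C[C@H]1OC(=O)[C@@H]2C(O)=C3C(=O)C(C(C)C)=C(OC)C(=O)[C@@H]3[C@@](C)(CCC(=O)OCC)[C@H]12 | intermediate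
18 | quinone lactone (11,14-quinone of 19) | C[C@H]1OC(=O)[C@@H]2C(=O)C3=C(C(=O)C(OC)=C(C(C)C)C3=O)[C@@](C)(CCC(=O)OCC)[C@H]12 | intermediate
19 | hydroquinone β-keto-γ-lactone: 11,14-dihydroxy-12-methoxy-13-isopropyl-7-oxo tetralone; γ-lactone C6–C21(=O)–O–C4 cis-fused at C5–C6; 4R with 4-CH3 trans to C10; 5α-H, 6α-H, 10β-CH3, 10α-CH2CH2CO2Et | C[C@H]1OC(=O)[C@@H]2C(=O)c3c(O)c(C(C)C)c(OC)c(O)c3[C@@](C)(CCC(=O)OCC)[C@H]12 | intermediate
20 | β-keto acid (C6–CO2H, C4–OH and C3 acid free) | C[C@@H](O)[C@@H]1[C@H](C(=O)O)C(=O)c2c(O)c(C(C)C)c(OC)c(O)c2[C@@]1(C)CCC(=O)O | intermediate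
21 | hydroxy acid (4R carbinol, C6H2) | C[C@@H](O)[C@@H]1CC(=O)c2c(O)c(C(C)C)c(OC)c(O)c2[C@@]1(C)CCC(=O)O | intermediate
22 | quinone diketone (11,14-quinone of 23) | CC(=O)[C@@H]1CC(=O)C2=C(C(=O)C(OC)=C(C(C)C)C2=O)[C@@]1(C)CCC(=O)O | intermediate
23 | methyl ketone (C4=O), hydroquinone acid | CC(=O)[C@@H]1CC(=O)c2c(O)c(C(C)C)c(OC)c(O)c2[C@@]1(C)CCC(=O)O | intermediate
24 | CNP0249049.1 | C=C(C)[C@@H]1CC(=O)c2c(O)c(C(C)C)c(OC)c(O)c2[C@@]1(C)CCC(=O)O | target

**Count and risks**

Total steps: 15. Longest linear sequence: 11 (steps 1–5 and 10–15).

Steps most likely to fail: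

1. Step 12. The ester tether has to leave its preferred rotamer, so the cycloaddition may be slow. It may then lose to bimolecular Michael addition of the enol carbon C6 to C9 of a second quinone, to closure through oxygen, or to loss of the C5 configuration by tautomerisation at the stage of 18. The fallback uses known chemistry, sets out from 14 and returns at 18. It makes the two bonds by radicals on the arene instead of pericyclically on the quinone.
   - Mn(OAc)3·2H2O (2.2 equiv) in degassed AcOH at 70 °C oxidises the β-keto ester of 14 to the C6 radical (oxidative free-radical cyclisation with trivalent manganese).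
   - This radical closes 5-exo on C5 under the same A(1,3) control. The tertiary C10 radical adds to C9 of the trimethoxyarene and rearomatises to the trimethyl ether lactone F1.
   - The closure is not stereospecific at C10, so the C10 epimers would have to be separated.
   - (NH4)2Ce(NO3)6 in MeCN–H2O then demethylates F1 oxidatively to 18, which the dithionite wash of step 12 takes to 19.

2. Step 11. Tetravalent cerium may oxidise the β-dicarbonyl unit by one electron (radical closure onto the alkene), the ring may be nitrated, or water may add to C9 of the acyl quinone. The fallback sets out from 14 and returns at 15 by a two-electron route through a phenol.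
   - BCl3 (CH2Cl2, −78 to −20 °C) removes only the C14 methyl group, which is chelated to the C7 ketone, and gives the C14 phenol F2.
   - PhI(OAc)2 in MeCN–H2O at 0 °C oxidises this para-methoxyphenol to 15.
   - F2 is kept cold and used at once, because an ortho-hydroxyaryl β-keto ester can close to a 4-hydroxycoumarin with loss of 7.

3. Step 15. The ylide may enolise the hindered C4 ketone with epimerisation at C5, or the tripotassium salt may dissolve and react poorly. The fallback sets out from 23 and returns at 24 by a Peterson olefination.
   - Me3SiCH2MgCl (excess) with dried CeCl3 in THF at −78 to 0 °C is a weakly basic nucleophile. It first forms the salts of the acid and the phenols and then adds to the C4 ketone to give the β-hydroxysilane F3 (both C4 epimers).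
   - Brief treatment with dilute H2SO4 in THF brings about the elimination, and both epimers give the same 1,1-disubstituted alkene 24.

Further compounds
F1 | step 12 | trimethyl ether lactone (11,12,14-trimethoxy analogue of 19) | C[C@H]1OC(=O)[C@@H]2C(=O)c3c(OC)c(C(C)C)c(OC)c(OC)c3[C@@](C)(CCC(=O)OCC)[C@H]12
F2 | step 11 | C14 phenol (14 with the methoxy group ortho to the ketone cleaved) | CCOC(=O)CC/C(C)=C/[C@@H](C)OC(=O)CC(=O)c1cc(OC)c(OC)c(C(C)C)c1O
F3 | step 15 | β-hydroxysilane (C4 tertiary carbinol with CH3 and CH2SiMe3, both C4 epimers) | CC(O)(C[Si](C)(C)C)[C@@H]1CC(=O)c2c(O)c(C(C)C)c(OC)c(O)c2[C@@]1(C)CCC(=O)O
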